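The pitfall in the delta run is to lay a ruler along the sagging target and carry the fall on to 3.0 d, when the steps between the readings are shrinking.

the same everywhere: catalyst 0.69 mM; temperature 35 °C

| flask | starting material | protic impurity | remark | time |
|---|---|---|---|---|
| delta | 0.10 M | 0.010 M | the very flask that is asked about, followed so far |  |
| zeta | 0.20 M | 0.010 M | run made earlier |  |
| flask | 0.10 M | 0.0100 M |  | 3.0 d |

- delta (time / h: target / %, starting material / %): 5.00: 21.0, 29.5; 8.00: 23.2, 21.3; 12.0: 23.5, 13.2; 20.0: 22.0, 6.3; 40.0: 17.1, 0.9; 60.0: 15.8, 0
- zeta (time / h: target / %, starting material / %): 0.250: 1.1, 88.4; 0.333: 4.0, 85.1; 0.667: 5.9, 73.5; 1.00: 8.1, 65.2; 1.50: 10.6, 57.6; 3.00: 16.6, 40.7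

(readings scatter by 0.5 percentage points)

- removed target is counted in
- additions bring no volume worth counting
- the earlier runs do not show what temperature does; that part of a forecast is a guess

- violet: change nothing and wait 40 h more
- amber: at 3.0 d take out 90% of the target then present, then wait 40 h
- green: at 3.0 d add catalyst, 50.0% of the amount charged, then wait 40 h
- ochre: at 3.0 d raise the temperature by 25 K, then wait 40 h

1. target, in percent of the starting material first charged, at 3.0 d
2. what to do for the largest gain in target; "none" if nothing gains more than 2 percentage points (violet / amber / green / ochre / none)
3. target present, with what was taken out counted in, in percent of the starting material first charged, after violet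
4. target present, with what was taken out counted in, in percent of the starting material first charged, after green

The zeta run, with twice the starting material and the same catalyst, holds at 3.00 h target worth 28.0% of what has gone, so species I cannot see take the rest. In the delta run the starting material reads 0% at 60.0 h, so added catalyst finds little to turn. The target's steps there, 4.9 percentage points and then 1.3 points, shrink 3.77-fold per 20.0 h, which makes 10.4 h the relaxation half-life of the sag, the time in which the distance to the coming level halves; it is a rough reading, because the small step carries the scatter. The level reads 15.3%, so my reckoning puts the delta flask at 15.5% at 3.0 d. But that is 0.20 points above the level, less than the margin, so I expect violet and green to gain nothing. The wait is longer than the half-life, so if the level is a balance, amber refills in time, and I back amber, since the runs show no effect of temperature.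

The forecast gives 15.2% (14% to 16%), a little below mine, then 15% after violet and 14.8% after green, and it picks amber, holding that “the levelling-off looks like an equilibrium between the target and a by-product”.

The flask gives 15.7% at 3.0 d, 15.7% after violet and 15.7% after green; amber gains 10 points but ochre gains 19 points, more than any other option.

    starting material ⇌ other conformer (K = 0.760, k = 0.410 /h, Ea = 108 kJ/mol, ΔH = −57.0 kJ/mol)
    starting material + catalyst → catalyst + target (k = 150 /M/h, Ea = 52.0 kJ/mol)
    catalyst + other conformer → catalyst + isomer of the product A (k = 160 /M/h, Ea = 50.0 kJ/mol)
    target ⇌ isomer of the product B (K = 2.50, k = 0.0910 /h, Ea = 102 kJ/mol, ΔH = −49.0 kJ/mol)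
    other conformer + protic impurity → quenched substrate (k = 31.0 /M/h, Ea = 58.0 kJ/mol)
    (constants at 35 °C)

In this flask the wait counts 3.83 of the half-lives I read off the sag, and 7.35 of the 5.44 h relaxation half-life that the step between target and isomer of the product B has by itself, both ways together, and violet moves the target by −0.058 points. The neighbouring flask, run at 50 °C with the same charges, takes the same count: the scheme gives a forward rate of 0.578 /h and an equilibrium constant of 1.03 between target and isomer of the product B, hence a relaxation half-life of 0.609 h, and 3.0 d holds 118 of those. That flask ends with target at 35.0% and isomer of the product B at 36.0%.

All runs come from a simulation with constants of no real substance, noise included.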